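The plan rests on tracing the ten-membered carbocycle back to an eight-membered cyclic enol ether. The feature exploited is the 1,5-relationship, inside the ten-membered ring, between the C1 oxygen function (taken one level up, as a ketone) and the E C4=C5 double bond, bridged by C2–C3. A Claisen [3,3] shift of the allyl vinyl ether C2=C1–O–C5–C4=C3 forms C2–C3, breaks O–C5 and so delivers carbocycle, C1 ketone and trisubstituted alkene in one operation. Its precursor is a 2-methylene-8-isopropenyloxocane, cis-fused at C6–C7 to the five-membered lactone ring masked as its methyl acetal, with O8 as PMB ether and C9 as a silyl ether, which keeps C10 configurationally safe.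

Key step: step 18

Numbering: germacrane numbering is used for all intermediates. C1 is the methoxy carbon, C2 and C3 are ring CH2, C4 is the methyl-bearing alkene carbon, C5 the alkene CH, C6 the lactone O–CH and C7 the ring-fusion CH. C8 is the acyloxy CH, C9 the ketone, C10 CHMe, C11 the lactone CHMe and C12 the lactone C=O.

Assumption: the two acetal carbons (C12, drawn with OMe trans to the C11 methyl group, and the benzylidene CH on O8/O9, left undefined in the SMILES) arise as epimer mixtures that are carried on unseparated, since both centres vanish later.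

Abbreviations: PMB 4-methoxybenzyl; TES triethylsilyl; TBS tert-butyldimethylsilyl; DMP Dess–Martin periodinane; MNBA 2-methyl-6-nitrobenzoic anhydride; PPTS pyridinium 4-toluenesulfonate; DMAP 4-dimethylaminopyridine; MS molecular sieves.

Step 1
Reactants: 1 (1S,5R)-2-oxabicyclo[3.3.0]oct-6-en-3-one
Product: 3 exo-C11-methyl bicyclic lactone, via lithium enolate 2 (not isolated)
Conditions: LiN(i-Pr)2, THF, −78 °C; MeI, −78 to −40 °C
Reagents that add atoms: iodomethane, CI; lithium diisopropylamide, [Li+].CC(C)[N-]C(C)C (Li in 2 only)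
Why: Kinetic lactone enolate alkylation: the cup-shaped cis-bicyclo[3.3.0]octene enolate should accept MeI only on its convex face, which sets C11 with the methyl group cis to H6 and H7 as in the target.

Step 2
Reactants: 3 exo-C11-methyl bicyclic lactone
Product: 5 bicyclic C12 methyl acetal, via lactol 4 (not isolated)
Conditions: i-Bu2AlH, CH2Cl2, −78 °C; then HCl in MeOH, −78 °C to rt
Reagents that add atoms: methanol, CO
Why: Partial lactone reduction with i-Bu2AlH stops at the aluminium hemiacetal at −78 °C, and Fischer-type acetalisation of the released lactol masks C12, so that the later Grignard, hydride and titanium carbene reagents meet no second carbonyl group.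

Step 3
Reactants: 5 bicyclic C12 methyl acetal
Product: 6 exo C8–C9 epoxide
Conditions: mCPBA, NaHCO3, CH2Cl2, 0 °C
Reagents that add atoms: 3-chloroperoxybenzoic acid, OOC(=O)c1cccc(Cl)c1
Why: Prilezhaev epoxidation: the peracid should approach the C8=C9 alkene from the open convex face of the bicycle, which fixes the C8–O bond (cis to H7) that is kept to the end.

Step 4
Reactants: 6 exo C8–C9 epoxide
Product: 9 allylic alcohol (C8 exo-OH; C9=C5), via hydroxy selenide 7 (not isolated), via selenoxide 8 (not isolated)
Conditions: (PhSe)2, NaBH4, EtOH, rt to 50 °C; then THF, 30% H2O2, NaHCO3, 0 °C to rt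
Reagents that add atoms: diphenyl diselenide, c1ccc(cc1)[Se][Se]c1ccccc1 (PhSe in 7 and 8 only); hydrogen peroxide, OO (O in 8 only)
Why: Epoxide-to-allylic-alcohol transposition by selenide opening and selenoxide syn-elimination: PhSe− should open the exo epoxide anti at C9, the carbon remote from the ring fusion, so the C8–O bond is untouched, and the selenoxide eliminates away from the carbinol carbon toward C5.

Step 5
Reactants: 9 allylic alcohol
Product: 11 C5,C8,C9-triol, via hydroxy dialdehyde 10 (not isolated)
Conditions: O3, CH2Cl2/MeOH, −78 °C (stopped at first excess); Me2S; NaBH4, 0 °C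
Reagents that add atoms: ozone, [O-][O+]=O
Why: Ozonolysis with reductive work-up cuts the C9=C5 alkene into the two chain ends without touching C6, C7, C8 or C11, and immediate borohydride reduction avoids handling an epimerisable hydroxy dialdehyde whose two aldehyde groups could not be told apart.

Step 6
Reactants: 11 C5,C8,C9-triol
Product: 12 O8/O9 4-methoxybenzylidene acetal with free C5 primary alcohol
Conditions: 4-MeOC6H4CH(OMe)2, PPTS (cat.), CH2Cl2, rt
Reagents that add atoms: 4-methoxybenzaldehyde dimethyl acetal, COC(OC)c1ccc(OC)cc1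
Why: Acid-catalysed transacetalisation under thermodynamic control prefers the five-membered dioxolane on the vicinal C8/C9 diol over any seven- or eight-membered alternative, which differentiates the two primary alcohols and leaves only C5–OH free.

Step 7
Reactants: 12 O8/O9 benzylidene acetal alcohol
Product: 13 C5 aldehyde
Conditions: DMP, NaHCO3, CH2Cl2, 0 °C to rt
Reagents that add atoms: none
Why: Buffered Dess–Martin oxidation is essentially neutral, so the aldehyde should form without epimerisation at C6 and without harm to either acetal.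

Step 8
Reactants: 13 C5 aldehyde; 14 isopropenylmagnesium bromide
Product: 15 (5R)-isopropenyl carbinol
Conditions: MgBr2·OEt2, CH2Cl2, −78 °C; then 14 (THF solution), −78 °C
Reagents that add atoms: none
Why: Chelation-controlled (Cram chelate) Grignard addition: magnesium ties the aldehyde oxygen to the ring oxygen O6 and the nucleophile should enter from the side of H6, away from C7, giving the 5,6-syn (5R) carbinol, a centre that is consumed in step 18 but shapes its transition state.

Step 9
Reactants: 15 (5R)-isopropenyl carbinol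
Product: 16 C5 TES ether
Conditions: Et3SiCl, imidazole, CH2Cl2, 0 °C
Reagents that add atoms: chlorotriethylsilane, CC[Si](Cl)(CC)CC
Why: Standard silylation of a secondary alcohol, chosen because a TES ether survives the hydride, oxidation and boron aldol steps yet can later be removed beside a TBS ether.

Step 10
Reactants: 16 C5 TES ether
Product: 17 C8 PMB ether with free C9 primary alcohol
Conditions: i-Bu2AlH, CH2Cl2, −78 to 0 °C; aq. potassium sodium tartrate
Reagents that add atoms: none
Why: Regioselective reductive opening of a 4-methoxybenzylidene acetal: aluminium binds the less hindered primary oxygen O9, that C–O bond breaks and hydride goes to the benzylic carbon, so PMB stays on O8 and the C9 alcohol is released, while the less ionisable C12 methyl acetal should not react at this temperature.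

Step 11
Reactants: 17 C8 PMB ether C9 alcohol
Product: 18 C9 aldehyde
Conditions: DMP, NaHCO3, CH2Cl2, 0 °C to rt
Reagents that add atoms: none
Why: Buffered Dess–Martin oxidation gives the α-alkoxy aldehyde without epimerisation at C8 and tolerates TES, PMB, the acetal and the alkene.

Step 12
Reactants: 18 C9 aldehyde; 19 (R)-4-benzyl-3-propionyloxazolidin-2-one
Product: 21 9,10-syn aldol imide, via boron enolate 20 (not isolated)
Conditions: 19, n-Bu2BOTf, Et3N, CH2Cl2, −78 to 0 °C; 18, −78 to 0 °C; pH 7 buffer, MeOH, H2O2, 0 °C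
Reagents that add atoms: dibutylboron triflate, CCCCB(CCCC)OS(=O)(=O)C(F)(F)F (boron in 20 only)
Why: Evans syn-aldol reaction: the Z-boron enolate reacts through a Zimmerman–Traxler chair whose facial bias comes from the (R)-benzyl auxiliary, which sets C10 in the target configuration together with a 9,10-syn carbinol, and reagent control should override the modest opposing Felkin-type bias of the α-alkoxy aldehyde.

Step 13
Reactants: 21 9,10-syn aldol imide
Product: 22 C9 TBS ether imide
Conditions: TBSOTf, 2,6-lutidine, CH2Cl2, −78 to −20 °C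
Reagents that add atoms: tert-butyldimethylsilyl triflate, CC(C)(C)[Si](C)(C)OS(=O)(=O)C(F)(F)F
Why: Silyl triflate silylation of an aldol carbinol without retro-aldol cleavage; holding C9 at the alcohol level means that C10 is never flanked by two carbonyl groups and that no ketal has to be hydrolysed next to a β-methoxy group later.

Step 14
Reactants: 22 C9 TBS ether imide
Product: 24 C1 carboxylic acid with C5 TES ether, via peroxy acid 23 (not isolated)
Conditions: LiOH, H2O2, THF/H2O, 0 °C; Na2SO3; dilute HCl to pH 4
Reagents that add atoms: hydrogen peroxide, OO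
Why: Hydroperoxide cleavage of an N-acyloxazolidinone: LiOOH attacks the exocyclic carbonyl group selectively and is too weakly basic to epimerise C10, and the auxiliary is recovered.

Step 15
Reactants: 24 C1 carboxylic acid with C5 TES ether
Product: 25 seco acid (C5–OH, C1 CO2H)
Conditions: PPTS, MeOH/CH2Cl2, 0 °C to rt
Reagents that add atoms: none
Why: Selective acid-catalysed methanolysis of a TES ether beside a hindered TBS ether, in which methanol as solvent makes any exchange at the C12 methyl acetal degenerate.

Step 16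
Reactants: 25 seco acid
Product: 27 eight-membered lactone (oxocan-2-one), via mixed anhydride 26 (not isolated)
Conditions: MNBA, DMAP, CH2Cl2, slow addition at high dilution, rt
Reagents that add atoms: 2-methyl-6-nitrobenzoic anhydride, Cc1cccc([N+](=O)[O-])c1C(=O)OC(=O)c1c(C)cccc1[N+](=O)[O-] (aroyl group in 26 only)
Why: Shiina macrolactonisation, a method proven on substituted eight-membered lactones: the cis-fused acetal ring at C6–C7 and the substituents at C8, C9 and C10 fold the chain so that C5–OH lies near the acylpyridinium carbon, and high dilution suppresses intermolecular acylation.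

Step 17
Reactants: 27 eight-membered lactone
Product: 28 2-methylene-8-isopropenyloxocane
Conditions: Cp2TiMe2, toluene, 75 °C, dark; filtration through basic alumina
Reagents that add atoms: dimethyltitanocene, C[Ti+2]C.c1cc[cH-]c1.c1cc[cH-]c1
Why: Petasis methylenation: thermally generated Cp2Ti=CH2 converts the only carbonyl group present into the exocyclic enol ether through an oxatitanacyclobutane, and the reagent is non-basic, so C10 should keep its configuration.

Step 18
Reactants: 28 2-methylene-8-isopropenyloxocane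
Product: 29 E-cyclodec-4-enone (C1 ketone)
Conditions: toluene (high dilution), i-Pr2NEt (trace), base-washed sealed tube, 170 °C
Reagents that add atoms: none
Why: On heating, the allyl vinyl ether C2=C1–O–C5–C4=C3 embedded in 28 undergoes a concerted suprafacial [3,3]-sigmatropic (Claisen) shift in which C2–C3 forms while O–C5 breaks, and the gain of the C1 carbonyl group makes it irreversible. The closest known reaction type is the methylenation/Claisen ring expansion of 2-methylene-6-vinyltetrahydropyrans to cyclooct-4-enones; the present case is its eight-to-ten homologue. The ten-membered ring is closed by two-atom enlargement of the oxocane, the termini C2 and C3 being held near each other by the existing ring, and not by end-to-end cyclisation of a chain. No new sp3 stereocentre arises (C2 and C3 are CH2 termini, so chair-like and boat-like arrays lead to the same compound), C5 loses its stereocentre, and C6, C7, C8, C9, C10 and C11 are spectators under these neutral conditions. The selectivity required is E geometry at C4=C5, which results only if C6 points outward (pseudo-equatorial, anti to C3) on C5 in the transition state. Three features of 28 should secure this: the C6–C10 tether is long enough to link an outward C6 with C1, the cis-fused acetal ring keeps the C5–C6–C7–C8 torsion small so that the tether folds back below the ring oxygen, and with the 5R configuration the inward array would force O6 and the acetal ring into the forming C2–C3 bond and against the C10 methyl group, whereas the outward array only places O6 in the alkene plane beside the C4 methyl group.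

Step 19
Reactants: 29 E-cyclodec-4-enone
Product: 30 C1 alcohol
Conditions: LiBH(s-Bu)3, THF, −78 °C; NaOH, H2O2, 0 °C
Reagents that add atoms: none
Why: Diastereoselective ketone reduction with a bulky hydride: the inner face of the C1 carbonyl group is blocked by the ring, so attack is peripheral and coincides with the Felkin–Anh mode (C9 perpendicular, C10 methyl beside the carbonyl oxygen), which should give the 1,10-anti alcohol with the target configuration at C1.

Step 20
Reactants: 30 C1 alcohol
Product: 31 C1 methyl ether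
Conditions: Me3OBF4, 1,8-bis(dimethylamino)naphthalene, 4 Å MS, CH2Cl2, rt
Reagents that add atoms: trimethyloxonium tetrafluoroborate, C[O+](C)C.F[B-](F)(F)F
Why: O-Methylation with Meerwein salt and a non-nucleophilic base needs no alkoxide, which avoids silyl migration from O9 to O1 and any epimerisation.

Step 21
Reactants: 31 C1 methyl ether
Product: 32 C12 lactol
Conditions: AcOH/THF/H2O (4:2:1), 45 °C
Reagents that add atoms: water, O
Why: Mild acetal hydrolysis of a 2-methoxytetrahydrofuran under conditions that spare hindered TBS and PMB ethers, carried out while every hydroxyl group is capped, so that the oxocarbenium ion can be trapped only by water and not by O9 to form a bridged acetal.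

Step 22
Reactants: 32 C12 lactol
Product: 33 γ-lactone with C8 PMB and C9 TBS ethers
Conditions: DMP, NaHCO3, CH2Cl2, rt
Reagents that add atoms: none
Why: Dess–Martin oxidation of the only free hydroxyl group turns the lactol into the cis-fused 6,12-lactone without affecting C11.

Step 23
Reactants: 33 γ-lactone with C8 PMB and C9 TBS ethers
Product: 34 C8 alcohol
Conditions: DDQ, CH2Cl2/pH 7 buffer, 0 °C
Reagents that add atoms: none
Why: Oxidative PMB cleavage with DDQ proceeds by hydride abstraction from the electron-rich benzyl ether under neutral conditions and leaves the alkene, lactone, methyl ether and TBS ether alone.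

Step 24
Reactants: 35 tiglic acid
Product: 36 (E)-2-methylbut-2-en-1-ol
Conditions: LiAlH4, Et2O, 0 °C to rt
Reagents that add atoms: none
Why: LiAlH4 reduction of a conjugated carboxylic acid occurs in the 1,2-sense and preserves the E alkene geometry.

Step 25
Reactants: 36 (E)-2-methylbut-2-en-1-ol
Product: 37 (2R,3R)-2,3-dimethyloxiran-2-ylmethanol
Conditions: Ti(OiPr)4 (cat.), D-(−)-diisopropyl tartrate (cat.), t-BuOOH, 4 Å MS, CH2Cl2, −20 °C; non-aqueous work-up, kept in solution
Reagents that add atoms: tert-butyl hydroperoxide, CC(C)(C)OO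
Why: Sharpless asymmetric epoxidation: the D-(−)-tartrate titanium catalyst delivers oxygen to the alkene face that gives the (2R,3R)-epoxy alcohol, and the stereospecific syn addition to the E alkene keeps the two methyl groups cis.

Step 26
Reactants: 37 (2R,3R)-2,3-dimethyloxiran-2-ylmethanol
Product: 38 (2S,3R)-2,3-dimethyloxirane-2-carboxylic acid
Conditions: RuCl3 (cat.), NaIO4, MeCN/EtOAc/H2O, 0 °C to rt
Reagents that add atoms: water, O
Why: Catalytic RuO4 oxidation of a primary epoxy alcohol to the glycidic acid leaves the oxirane intact, and the change of the C2 descriptor is only a change of priorities.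

Step 27
Reactants: 34 C8 alcohol; 38 (2S,3R)-2,3-dimethyloxirane-2-carboxylic acid
Product: 40 C8 epoxy ester with C9 TBS ether, via mixed anhydride 39 (not isolated)
Conditions: 38, 2,4,6-Cl3C6H2COCl, Et3N, toluene, rt; then 34, DMAP, toluene, rt to 60 °C
Reagents that add atoms: 2,4,6-trichlorobenzoyl chloride, O=C(Cl)c1c(Cl)cc(Cl)cc1Cl (aroyl group in 39 only)
Why: Yamaguchi esterification couples a hindered acid with a hindered secondary alcohol, and it is placed here because 34 carries no ketone, so forcing acylation cannot cause loss of methanol across C10–C1 or epimerisation at C8 or C10.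

Step 28
Reactants: 40 C8 epoxy ester with C9 TBS ether
Product: 41 C9 alcohol
Conditions: HF·pyridine, pyridine, THF, 0 °C to rt
Reagents that add atoms: none
Why: Fluoride-mediated desilylation in a buffered, weakly acidic medium should spare the glycidic ester and suppress the base-promoted 1,2-acyl shift from O8 to O9.

Step 29
Reactants: 41 C9 alcohol
Product: 42 target CNP0145898.1
Conditions: DMP, NaHCO3, CH2Cl2, 0 °C to rt
Reagents that add atoms: none
Why: Dess–Martin oxidation reveals the C9 ketone as the very last event under neutral conditions, so the β-methoxy and α-acyloxy ketone is never exposed to acid or base.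

Compound list
1 | (1S,5R)-2-oxabicyclo[3.3.0]oct-6-en-3-one | O=C1C[C@@H]2C=CC[C@@H]2O1 | starting material
2 | lithium enolate of 1 | [Li+].[O-]C1=C[C@@H]2C=CC[C@@H]2O1 | intermediate
3 | exo-C11-methyl bicyclic lactone (methyl on the convex face, cis to H6 and H7) | O=C1[C@@H](C)[C@@H]2C=CC[C@@H]2O1 | intermediate
4 | bicyclic lactol | O[C@@H]1[C@@H](C)[C@@H]2C=CC[C@@H]2O1 | intermediate
5 | bicyclic C12 methyl acetal | CO[C@@H]1[C@@H](C)[C@@H]2C=CC[C@@H]2O1 | intermediate
6 | exo C8–C9 epoxide (oxirane on the convex face) | CO[C@@H]1[C@@H](C)[C@@H]2[C@H]3O[C@H]3C[C@@H]2O1 | intermediate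
7 | trans hydroxy selenide (C8 exo-OH, C9 endo-SePh) | CO[C@@H]1[C@@H](C)[C@@H]2[C@@H](O)[C@H]([Se]c3ccccc3)C[C@@H]2O1 | intermediate
8 | selenoxide of 7 | CO[C@@H]1[C@@H](C)[C@@H]2[C@@H](O)[C@H]([Se](=O)c3ccccc3)C[C@@H]2O1 | intermediate
9 | allylic alcohol (C8 exo-OH, C9=C5) | CO[C@@H]1[C@@H](C)[C@@H]2[C@@H](O)C=C[C@@H]2O1 | intermediate
10 | C8-hydroxy C5,C9-dialdehyde | O=C[C@@H]1O[C@H](OC)[C@@H](C)[C@@H]1[C@@H](O)C=O | intermediate
11 | C5,C8,C9-triol on the 2-methoxytetrahydrofuran ring | OC[C@@H]1O[C@H](OC)[C@@H](C)[C@@H]1[C@@H](O)CO | intermediate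
12 | O8/O9 4-methoxybenzylidene acetal, free C5 primary alcohol | OC[C@@H]1O[C@H](OC)[C@@H](C)[C@@H]1[C@@H]3COC(O3)c2ccc(OC)cc2 | intermediate
13 | C5 aldehyde | O=C[C@@H]1O[C@H](OC)[C@@H](C)[C@@H]1[C@@H]3COC(O3)c2ccc(OC)cc2 | intermediate
14 | isopropenylmagnesium bromide | CC(=C)[Mg]Br | starting material
15 | (5R)-isopropenyl carbinol (O5/O6 syn) | C=C(C)[C@@H](O)[C@@H]1O[C@H](OC)[C@@H](C)[C@@H]1[C@@H]3COC(O3)c2ccc(OC)cc2 | intermediate
16 | C5 TES ether | C=C(C)[C@@H](O[Si](CC)(CC)CC)[C@@H]1O[C@H](OC)[C@@H](C)[C@@H]1[C@@H]3COC(O3)c2ccc(OC)cc2 | intermediate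
17 | C8 PMB ether, C9 primary alcohol | C=C(C)[C@@H](O[Si](CC)(CC)CC)[C@@H]1O[C@H](OC)[C@@H](C)[C@@H]1[C@@H](OCc2ccc(OC)cc2)CO | intermediate
18 | C9 aldehyde | C=C(C)[C@@H](O[Si](CC)(CC)CC)[C@@H]1O[C@H](OC)[C@@H](C)[C@@H]1[C@@H](OCc2ccc(OC)cc2)C=O | intermediate
19 | (R)-4-benzyl-3-propionyloxazolidin-2-one | CCC(=O)N1C(=O)OC[C@H]1Cc1ccccc1 | starting material
20 | Z-dibutylboron enolate of 19 | C/C=C(\OB(CCCC)CCCC)N1C(=O)OC[C@H]1Cc1ccccc1 | intermediate
21 | 9,10-syn aldol imide (9R,10R) | C=C(C)[C@@H](O[Si](CC)(CC)CC)[C@@H]1O[C@H](OC)[C@@H](C)[C@@H]1[C@@H](OCc2ccc(OC)cc2)[C@H](O)[C@@H](C)C(=O)N3C(=O)OC[C@H]3Cc4ccccc4 | intermediate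
22 | C9 TBS ether imide | C=C(C)[C@@H](O[Si](CC)(CC)CC)[C@@H]1O[C@H](OC)[C@@H](C)[C@@H]1[C@@H](OCc2ccc(OC)cc2)[C@H](O[Si](C)(C)C(C)(C)C)[C@@H](C)C(=O)N3C(=O)OC[C@H]3Cc4ccccc4 | intermediate
23 | C1 peroxy acid | C=C(C)[C@@H](O[Si](CC)(CC)CC)[C@@H]1O[C@H](OC)[C@@H](C)[C@@H]1[C@@H](OCc2ccc(OC)cc2)[C@H](O[Si](C)(C)C(C)(C)C)[C@@H](C)C(=O)OO | intermediate
24 | C1 carboxylic acid with C5 TES ether | C=C(C)[C@@H](O[Si](CC)(CC)CC)[C@@H]1O[C@H](OC)[C@@H](C)[C@@H]1[C@@H](OCc2ccc(OC)cc2)[C@H](O[Si](C)(C)C(C)(C)C)[C@@H](C)C(=O)O | intermediate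
25 | seco acid (C5–OH, C1 CO2H) | C=C(C)[C@@H](O)[C@@H]1O[C@H](OC)[C@@H](C)[C@@H]1[C@@H](OCc2ccc(OC)cc2)[C@H](O[Si](C)(C)C(C)(C)C)[C@@H](C)C(=O)O | intermediate
26 | mixed anhydride of 25 and 2-methyl-6-nitrobenzoic acid | C=C(C)[C@@H](O)[C@@H]1O[C@H](OC)[C@@H](C)[C@@H]1[C@@H](OCc2ccc(OC)cc2)[C@H](O[Si](C)(C)C(C)(C)C)[C@@H](C)C(=O)OC(=O)c3c(C)cccc3[N+](=O)[O-] | intermediate
27 | eight-membered lactone (O5–C1), cis-fused to the acetal ring at C6–C7 | O=C1O[C@H](C(C)=C)[C@@H]2O[C@H](OC)[C@@H](C)[C@@H]2[C@@H](OCc3ccc(OC)cc3)[C@H](O[Si](C)(C)C(C)(C)C)[C@H]1C | intermediate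
28 | 2-methylene-8-isopropenyloxocane (key-step precursor) | C=C1O[C@H](C(C)=C)[C@@H]2O[C@H](OC)[C@@H](C)[C@@H]2[C@@H](OCc3ccc(OC)cc3)[C@H](O[Si](C)(C)C(C)(C)C)[C@H]1C | intermediate
29 | E-cyclodec-4-enone with C1 ketone (key-step product) | O=C1CC/C(C)=C/[C@@H]2O[C@H](OC)[C@@H](C)[C@@H]2[C@@H](OCc3ccc(OC)cc3)[C@H](O[Si](C)(C)C(C)(C)C)[C@H]1C | intermediate
30 | C1 alcohol (O1 anti to the C10 methyl group) | O[C@H]1CC/C(C)=C/[C@@H]2O[C@H](OC)[C@@H](C)[C@@H]2[C@@H](OCc3ccc(OC)cc3)[C@H](O[Si](C)(C)C(C)(C)C)[C@H]1C | intermediate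
31 | C1 methyl ether | CO[C@H]1CC/C(C)=C/[C@@H]2O[C@H](OC)[C@@H](C)[C@@H]2[C@@H](OCc3ccc(OC)cc3)[C@H](O[Si](C)(C)C(C)(C)C)[C@H]1C | intermediate
32 | C12 lactol | CO[C@H]1CC/C(C)=C/[C@@H]2O[C@H](O)[C@@H](C)[C@@H]2[C@@H](OCc3ccc(OC)cc3)[C@H](O[Si](C)(C)C(C)(C)C)[C@H]1C | intermediate
33 | 6,12-γ-lactone with C8 PMB and C9 TBS ethers | CO[C@H]1CC/C(C)=C/[C@@H]2OC(=O)[C@@H](C)[C@@H]2[C@@H](OCc3ccc(OC)cc3)[C@H](O[Si](C)(C)C(C)(C)C)[C@H]1C | intermediate
34 | C8 alcohol | CO[C@H]1CC/C(C)=C/[C@@H]2OC(=O)[C@@H](C)[C@@H]2[C@@H](O)[C@H](O[Si](C)(C)C(C)(C)C)[C@H]1C | intermediate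
35 | tiglic acid | C/C=C(\C)C(=O)O | starting material
36 | (E)-2-methylbut-2-en-1-ol | C/C=C(\C)CO | intermediate
37 | (2R,3R)-2,3-dimethyloxiran-2-ylmethanol | OC[C@@]1(C)O[C@@H]1C | intermediate
38 | (2S,3R)-2,3-dimethyloxirane-2-carboxylic acid | OC(=O)[C@@]1(C)O[C@@H]1C | intermediate
39 | mixed anhydride of 38 and 2,4,6-trichlorobenzoic acid | O=C(OC(=O)[C@@]1(C)O[C@@H]1C)c1c(Cl)cc(Cl)cc1Cl | intermediate
40 | C8 epoxy ester with C9 TBS ether | CO[C@H]1CC/C(C)=C/[C@@H]2OC(=O)[C@@H](C)[C@@H]2[C@@H](OC(=O)[C@@]3(C)O[C@@H]3C)[C@H](O[Si](C)(C)C(C)(C)C)[C@H]1C | intermediate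
41 | C9 alcohol | CO[C@H]1CC/C(C)=C/[C@@H]2OC(=O)[C@@H](C)[C@@H]2[C@@H](OC(=O)[C@@]3(C)O[C@@H]3C)[C@H](O)[C@H]1C | intermediate
42 | CNP0145898.1 (1S,6S,7S,8R,10S,11S; side chain 2S,3R; 4E) | CO[C@H]1CC/C(C)=C/[C@@H]2OC(=O)[C@@H](C)[C@@H]2[C@@H](OC(=O)[C@@]2(C)O[C@@H]2C)C(=O)[C@H]1C | target

Total step count: 29. Longest linear sequence: 26 steps (steps 1–23 and 27–29). Steps 24–26 form the convergent side-chain branch.

Steps most likely to fail

Step 18 (key step).
- What may go wrong: the rearrangement may run through the array with C6 turned inward and so give the wrong alkene geometry, or traces of acid may move the exocyclic double bond into the ring before the shift occurs.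
- Fallback (sets out from 24, comes back at 29): the same C2–C3 bond is made and the same C5–O bond is broken, but stepwise on zerovalent palladium (Tsuji–Trost macrocyclisation), where E geometry follows from the syn π-allyl complex.
- Acid 24 is homologated with carbonyldiimidazole, then MgCl2, Et3N and potassium methyl malonate (Masamune–Brooks reaction), to the methyl β-keto ester F1.
- PPTS in MeOH frees the C5 allylic alcohol F2, and ClCO2Me with pyridine gives the allylic methyl carbonate F3.
- Slow addition to Pd(PPh3)4 in hot THF ionises the carbonate. The β-keto ester carbon C2 should attack the unsubstituted allyl terminus C3 to give the ten-membered E-configured cyclic β-keto ester F4.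
- Krapcho demethoxycarbonylation (LiCl, wet DMSO, 130 °C) leads to 29.

Step 16.
- What may go wrong: intermolecular acylation (oligomerisation) may outrun closure of the strained eight-membered ring at a hindered allylic alcohol.
- Fallback (sets out from 15, comes back at 27): the ester bond is made intermolecularly and the ring is closed at C9–C10 by carbon–carbon bond formation.
- i-Bu2AlH opens the acetal of 15 to the C5,C9-diol F5, and TBSCl with imidazole silylates only the primary hydroxyl group to give the C9 silyl ether F6.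
- 2-Bromopropanoyl bromide and pyridine acylate O5 to give the α-bromo ester F7. HF·pyridine then releases the primary alcohol F8, and Dess–Martin oxidation gives the bromo ester aldehyde F9.
- SmI2 in THF at high dilution closes the ring by an intramolecular Reformatsky reaction templated by trivalent samarium, giving the β-hydroxy lactone F10.
- The C9/C10 configuration of F10 is not secured by an auxiliary; it has to be checked, and the isomer drawn separated. TBSOTf with 2,6-lutidine then gives 27.

Step 27.
- What may go wrong: acyl transfer between an α-quaternary acid and a secondary alcohol wedged between the ring fusion and a silyl ether may be too slow, so that the activated acid decomposes first.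
- Fallback (sets out from 33, comes back at 42): the order of events is changed so that the hydroxyl group lies next to a flat carbonyl carbon.
- HF·pyridine converts 33 into the C9 alcohol F11, Dess–Martin oxidation gives the C9 ketone F12, and DDQ gives the α-hydroxy ketone F13.
- F13 is acylated with anhydride 39 and DMAP at or below rt to give 42 directly. The price is exposing the β-methoxy ketone to amine bases.

Further compounds
F1 | step 18 | methyl β-keto ester (C1 ketone, C2 CH2, CO2Me; C5 TES ether) | C=C(C)[C@@H](O[Si](CC)(CC)CC)[C@@H]1O[C@H](OC)[C@@H](C)[C@@H]1[C@@H](OCc2ccc(OC)cc2)[C@H](O[Si](C)(C)C(C)(C)C)[C@@H](C)C(=O)CC(=O)OC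
F2 | step 18 | C5 allylic alcohol of the β-keto ester | C=C(C)[C@@H](O)[C@@H]1O[C@H](OC)[C@@H](C)[C@@H]1[C@@H](OCc2ccc(OC)cc2)[C@H](O[Si](C)(C)C(C)(C)C)[C@@H](C)C(=O)CC(=O)OC
F3 | step 18 | allylic methyl carbonate | C=C(C)[C@@H](OC(=O)OC)[C@@H]1O[C@H](OC)[C@@H](C)[C@@H]1[C@@H](OCc2ccc(OC)cc2)[C@H](O[Si](C)(C)C(C)(C)C)[C@@H](C)C(=O)CC(=O)OC
F4 | step 18 | ten-membered E-configured cyclic β-keto ester (C2 epimers) | O=C1C(C(=O)OC)C/C(C)=C/[C@@H]2O[C@H](OC)[C@@H](C)[C@@H]2[C@@H](OCc3ccc(OC)cc3)[C@H](O[Si](C)(C)C(C)(C)C)[C@H]1C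
F5 | step 16 | C5,C9-diol with C8 PMB ether | C=C(C)[C@@H](O)[C@@H]1O[C@H](OC)[C@@H](C)[C@@H]1[C@@H](OCc2ccc(OC)cc2)CO
F6 | step 16 | C9 silyl ether with free C5 alcohol | C=C(C)[C@@H](O)[C@@H]1O[C@H](OC)[C@@H](C)[C@@H]1[C@@H](OCc2ccc(OC)cc2)CO[Si](C)(C)C(C)(C)C
F7 | step 16 | α-bromo ester (O5 2-bromopropanoate, C9 TBS ether) | C=C(C)[C@@H](OC(=O)C(C)Br)[C@@H]1O[C@H](OC)[C@@H](C)[C@@H]1[C@@H](OCc2ccc(OC)cc2)CO[Si](C)(C)C(C)(C)C
F8 | step 16 | primary alcohol of the bromo ester | C=C(C)[C@@H](OC(=O)C(C)Br)[C@@H]1O[C@H](OC)[C@@H](C)[C@@H]1[C@@H](OCc2ccc(OC)cc2)CO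
F9 | step 16 | bromo ester aldehyde | C=C(C)[C@@H](OC(=O)C(C)Br)[C@@H]1O[C@H](OC)[C@@H](C)[C@@H]1[C@@H](OCc2ccc(OC)cc2)C=O
F10 | step 16 | β-hydroxy lactone (eight-membered, C9–OH) | O=C1O[C@H](C(C)=C)[C@@H]2O[C@H](OC)[C@@H](C)[C@@H]2[C@@H](OCc3ccc(OC)cc3)[C@H](O)[C@H]1C
F11 | step 27 | C9 alcohol with C8 PMB ether | CO[C@H]1CC/C(C)=C/[C@@H]2OC(=O)[C@@H](C)[C@@H]2[C@@H](OCc3ccc(OC)cc3)[C@H](O)[C@H]1C
F12 | step 27 | C9 ketone with C8 PMB ether | CO[C@H]1CC/C(C)=C/[C@@H]2OC(=O)[C@@H](C)[C@@H]2[C@@H](OCc3ccc(OC)cc3)C(=O)[C@H]1C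
F13 | step 27 | α-hydroxy ketone (C8–OH, C9 ketone) | CO[C@H]1CC/C(C)=C/[C@@H]2OC(=O)[C@@H](C)[C@@H]2[C@@H](O)C(=O)[C@H]1C
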